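**Plan**

1. Retrosynthetic cuts: first the two ester C–O bonds and the C8 carbonyl, then C7–C11 (isopropenyl) and C8–O, then C1–C10 and C4–C5 together. The last cut opens ring A into a four-carbon 2-oxy diene (C1=C2–C3(O)=C4, C15 on C4) and the C5=C10 bond of 3-methylcyclohex-2-enone (ring B).
2. Enabling feature: in ring A (C1–C5, C10) the C3 oxygen lies between C2 and the methyl-bearing C4, and C10 is α and C5 β to the C9 oxygen of ring B. A silyl enol ether diene and an enone are therefore matched in polarity (C4 to C5, C1 to C10).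
3. The diene is used as a 4-silyloxy-2H-thiopyran. A temporary sulfur atom ties C15 to C1, so C15 sits on the inside of the diene and the endo adduct carries the C4 and C5 methyls cis. Sulfur is also a second donor, and Raney Ni later cuts both C–S bonds (C15H3, C1H2).
4. Forward order: ring B is bought and ring A closes in step 3. Then follow desulfurisation, cis-to-trans equilibration at C10, the C7=C8 enone, isopropenyl cuprate, C3 reduction and angeloylation, C8 oxygenation, C9 reduction and acylation, and C8 alcohol to ketone. The (E)-acid is made separately.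
5. Stereochemistry: C5 from a chiral Lewis acid; C4 from C5 (bridge plus endo rule); C10 by thermodynamic epimerisation; C7 by cuprate attack anti to the axial C5 methyl; C3 by dissolving-metal reduction; C9 by hydride attack anti to the axial C8 silyloxy group; alkene geometries from angelic acid and a syn-carbocupration.

Key step: step 3

Numbering: eremophilane numbering (ring A = C1–C5, C10; ring B = C5–C10; C14 on C5, C15 on C4, C11–C13 isopropenyl); β is the face of the C5 methyl.

Assumption: the (S)-configured catalyst of step 3 is taken to open the face of C5=C10 that leads to the (5R) adduct (α-C–H/carbonyl binding model); if the sense is opposite, its enantiomer is used without other change.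

**Route**

Step 1
Reactants: 1 thian-4-one (tetrahydro-4H-thiopyran-4-one)
Product: 3 2,3-dihydro-4H-thiopyran-4-one, via 2-chlorothian-4-one 2 (not isolated)
Conditions: N-chlorosuccinimide, pyridine, CH2Cl2, 0 °C → rt
Reagents that add atoms: none
Why: α-chlorination of the sulfide (chlorosulfonium, Pummerer-type shift) followed by pyridine-induced loss of HCl toward the acidic C3 hydrogen should give the vinylogous thioester; no stereocentre remains.

Step 2
Reactants: 3 2,3-dihydro-4H-thiopyran-4-one
Product: 4 4-[(triisopropylsilyl)oxy]-2H-thiopyran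
Conditions: i-Pr3SiOTf, Et3N, CH2Cl2, 0 °C
Reagents that add atoms: triisopropylsilyl triflate, CC(C)[Si](C(C)C)(C(C)C)OS(=O)(=O)C(F)(F)F
Why: soft enolisation can remove only the C3 hydrogens α to the carbonyl, so O-silylation should give the cross-conjugated silyl dienol ether, a 2-silyloxy diene locked s-cis in the ring.

Step 3
Reactants: 4 4-[(triisopropylsilyl)oxy]-2H-thiopyran; 5 3-methylcyclohex-2-en-1-one
Product: 6 endo cycloadduct, 1β,15-epithio-3-(triisopropylsilyloxy)-11,12,13-trinor-10βH-eremophil-2-en-9-one
Conditions: (S)-3,3-diphenyl-1-(2-methylphenyl)tetrahydro-1H,3H-pyrrolo[1,2-c][1,3,2]oxazaborole (20 mol %), AlBr3 (16 mol %), CH2Cl2, −40 → −20 °C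
Reagents that add atoms: none
Why: Proposed new method: the AlBr3-activated oxazaborolidine binds the C9 carbonyl of 5 with the C10–H held by the catalyst oxygen, and the push–push diene 4 (sulfur on C1, silyloxy on C3) attacks the β-carbon C5 with its enol-ether carbon C4 and closes C1–C10 in an asynchronous endo [4+2], at the limit a Mukaiyama–Michael addition followed by a 6-(enolexo)-endo-trig Michael closure. The closest known reactions are the cationic-oxazaborolidine Diels–Alder of cyclohex-2-enone with 2-silyloxydienes, the AlBr3/AlMe3-promoted Diels–Alder of 3-methylcyclohex-2-enone that builds quaternary carbons, and Diels–Alder reactions of 2H-thiopyrans as masked (Z)-dienes. Ring A closes as the six-membered carbocycle of the cycloadduct, and the sulfur bridge makes it one ring of a 2-thiabicyclo[2.2.2]octene. C5 is set in the absolute sense by the catalyst, which leaves one face of C5=C10 open; C4 follows from C5 because the bridge holds C15 inside the diene and the endo position of the C9 carbonyl then puts C15 cis to the C5 methyl; C1 and C10 follow from suprafacial addition (C10 cis, corrected in step 5). The step needs regio-, endo- and face-selectivity: both donors polarise C4 toward the enone β-carbon, the rigid cyclic diene under Lewis acid favours endo, and the catalyst controls the face.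

Step 4
Reactants: 6 endo cycloadduct
Product: 7 3-(triisopropylsilyloxy)-11,12,13-trinor-10βH-eremophil-2-en-9-one (cis-fused)
Conditions: Raney Ni (W-2, deactivated in boiling acetone), EtOH, rt
Reagents that add atoms: none
Why: Raney Ni hydrogenolysis of both C–S bonds (the allylic C1–S first) should leave C1 as CH2 and C15 as CH3 without touching C4, C5 or C10, and the hindered trisubstituted silyl enol ether and the ketone are expected to survive on the deactivated catalyst.

Step 5
Reactants: 7 cis-fused silyl enol ether ketone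
Product: 8 3-(triisopropylsilyloxy)-11,12,13-trinor-10αH-eremophil-2-en-9-one (trans-fused)
Conditions: NaOMe (0.3 equiv), MeOH/THF, rt
Reagents that add atoms: none
Why: epimerisation through the C9 enolate should convert the cis- into the more stable trans-fused ketone (as for related 4a-methyl-1-decalones), which sets C10 under thermodynamic control; C4 cannot epimerise because C3 is still an enol ether.

Step 6
Reactants: 8 trans-fused silyl enol ether ketone
Product: 10 11,12,13-trinor-10αH-eremophil-7-ene-3,9-dione, via dienone silyl enol ether 9 (not isolated)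
Conditions: LiN(i-Pr)2, THF, −78 °C; PhS(Cl)=N-t-Bu, −78 °C; then Bu4NF, AcOH, THF, 0 °C
Reagents that add atoms: none
Why: kinetic deprotonation at the C8 methylene (not the tertiary C10), S-sulfinimidoylation of the enolate and syn-elimination (one-pot ketone dehydrogenation) should give the C7=C8 enone; buffered fluoride then releases the C2=C3 enolate, which is protonated at C2, so C4 is untouched.

Step 7
Reactants: 10 enedione
Product: 11 9-(tert-butyldimethylsilyloxy)-7βH,10αH-eremophila-8,11-dien-3-one
Conditions: CH2=C(CH3)MgBr (2.2 equiv), CuBr·SMe2 (1.1 equiv), THF, −78 °C; then t-BuMe2SiCl, HMPA, Et3N, −78 → 0 °C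
Reagents that add atoms: isopropenylmagnesium bromide, C=C(C)[Mg]Br; tert-butyldimethylsilyl chloride, CC(C)(C)[Si](C)(C)Cl
Why: cuprate 1,4-addition to the enone (the saturated C3 ketone is inert at −78 °C) with O-silylation of the enolate; the axial C5 methyl shields the β face at C7, so the isopropenyl group should enter from the α face and end up equatorial (7α).

Step 8
Reactants: 11 silyl enol ether ketone
Product: 12 9-(tert-butyldimethylsilyloxy)-7βH,10αH-eremophila-8,11-dien-3α-ol
Conditions: Li, NH3(l), THF, t-BuOH, −78 °C; NH4Cl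
Reagents that add atoms: none
Why: dissolving-metal reduction of the C3 ketone is governed by product stability and should give the equatorial 3α-alcohol (the axial epimer would be syn-axial to the C5 methyl), while the silyl enol ether and the isolated alkene are not reduced.

Step 9
Reactants: 12 3α-alcohol; 13 angelic acid, (Z)-2-methylbut-2-enoic acid
Product: 15 3α-angeloyloxy-9-(tert-butyldimethylsilyloxy)-7βH,10αH-eremophila-8,11-diene, via mixed anhydride 14 (not isolated)
Conditions: 13, 2,4,6-Cl3C6H2COCl, Et3N, toluene, rt; then 12, DMAP, rt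
Reagents that add atoms: none
Why: Yamaguchi esterification through the mixed anhydride acylates the equatorial alcohol under conditions known to keep the (Z)-geometry of angelates; no stereocentre changes.

Step 10
Reactants: 15 angelate silyl enol ether
Product: 17 3α-angeloyloxy-8α-(tert-butyldimethylsilyloxy)-7βH,10αH-eremophil-11-en-9-one, via silyloxy epoxide 16 (not isolated)
Conditions: dimethyldioxirane (acetone solution, 1.05 equiv), CH2Cl2, −78 → 0 °C; then rt
Reagents that add atoms: dimethyldioxirane, CC1(C)OO1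
Why: Rubottom oxidation: the dioxirane epoxidises the electron-rich silyl enol ether in preference to the 1,1-disubstituted alkene and the enoate, from the α face (axial at C8, anti to the C5 methyl), and a 1,4-silyl shift on warming gives the 8α-silyloxy ketone; C8 serves only as a control element for step 11.

Step 11
Reactants: 17 8α-silyloxy ketone
Product: 18 3α-angeloyloxy-8α-(tert-butyldimethylsilyloxy)-7βH,10αH-eremophil-11-en-9α-ol
Conditions: NaBH4, CeCl3·7H2O, MeOH/CH2Cl2, −78 → −40 °C
Reagents that add atoms: none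
Why: Luche-type borohydride reduction: the α side of C9 is blocked by the axial 8α-silyloxy group, so hydride should enter from the β face, anti to the axial C–O bond (polar α-alkoxy effect), and give the equatorial 9α-alcohol, which is also the stable epimer; low temperature and CeCl3 suppress C8 epimerisation and 1,2-silyl migration.

Step 12
Reactants: 19 ethyl but-2-ynoate
Product: 20 ethyl (E)-3-methylpent-2-enoate
Conditions: EtMgBr, CuI, THF, −78 °C; aq. NH4Cl, −78 °C
Reagents that add atoms: ethylmagnesium bromide, CC[Mg]Br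
Why: syn-carbocupration of the ynoate places ethyl and copper cis, so protonation at low temperature should give the (E)-enoate (methyl cis to the ester) stereospecifically.

Step 13
Reactants: 20 ethyl (E)-3-methylpent-2-enoate
Product: 21 (E)-3-methylpent-2-enoic acid
Conditions: LiOH, THF/H2O, rt; then 1 M HCl
Reagents that add atoms: lithium hydroxide, [Li+].[OH-]
Why: saponification of the ethyl ester does not touch the trisubstituted (E)-alkene.

Step 14
Reactants: 18 9α-alcohol; 21 (E)-3-methylpent-2-enoic acid
Product: 23 3α-angeloyloxy-8α-(tert-butyldimethylsilyloxy)-9α-[(E)-3-methylpent-2-enoyloxy]-7βH,10αH-eremophil-11-ene, via mixed anhydride 22 (not isolated)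
Conditions: 21, 2,4,6-Cl3C6H2COCl, Et3N, toluene, rt; then 18, DMAP, rt → 40 °C
Reagents that add atoms: none
Why: Yamaguchi esterification of the hindered equatorial C9 alcohol through the mixed anhydride, with retention at C9.

Step 15
Reactants: 23 diester silyl ether
Product: 24 3α-angeloyloxy-9α-[(E)-3-methylpent-2-enoyloxy]-7βH,10αH-eremophil-11-en-8α-ol
Conditions: HF·pyridine, pyridine, THF, 0 °C → rt
Reagents that add atoms: none
Why: acidic fluoride cleaves the secondary silyl ether without the basic conditions that would move the acyl group from O9 to the cis O8.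

Step 16
Reactants: 24 8α-alcohol
Product: 25 target, (3R,4R,5R,7S,9S,10R)-3α-angeloyloxy-9α-[(E)-3-methylpent-2-enoyloxy]-7βH,10αH-eremophil-11-en-8-one
Conditions: Dess–Martin periodinane, NaHCO3, CH2Cl2, 0 °C → rt
Reagents that add atoms: none
Why: buffered Dess–Martin oxidation converts the C8 alcohol into the ketone under neutral conditions, so the α-stereocentres C7 and C9 (both already in their stable equatorial configuration) and the β,γ-position of the isopropenyl group should not be disturbed.

**Compound list**

1 | thian-4-one | O=C1CCSCC1 | starting material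
2 | 2-chlorothian-4-one (racemic) | O=C1CCSC(Cl)C1 | intermediate
3 | 2,3-dihydro-4H-thiopyran-4-one | O=C1CCSC=C1 | intermediate
4 | 4-[(triisopropylsilyl)oxy]-2H-thiopyran | S1CC=C(O[Si](C(C)C)(C(C)C)C(C)C)C=C1 | intermediate
5 | 3-methylcyclohex-2-en-1-one | CC1=CC(=O)CCC1 | starting material
6 | 1β,15-epithio-3-(triisopropylsilyloxy)-11,12,13-trinor-10βH-eremophil-2-en-9-one (endo adduct) | C1C[C@]2(C)[C@@H](CS3)C(O[Si](C(C)C)(C(C)C)C(C)C)=C[C@@H]3[C@@H]2C(=O)C1 | intermediate
7 | 3-(triisopropylsilyloxy)-11,12,13-trinor-10βH-eremophil-2-en-9-one | C1C[C@]2(C)[C@@H](C)C(O[Si](C(C)C)(C(C)C)C(C)C)=CC[C@@H]2C(=O)C1 | intermediate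
8 | 3-(triisopropylsilyloxy)-11,12,13-trinor-10αH-eremophil-2-en-9-one | C1C[C@]2(C)[C@@H](C)C(O[Si](C(C)C)(C(C)C)C(C)C)=CC[C@H]2C(=O)C1 | intermediate
9 | 3-(triisopropylsilyloxy)-11,12,13-trinor-10αH-eremophila-2,7-dien-9-one | O=C1C=CC[C@]2(C)[C@@H](C)C(O[Si](C(C)C)(C(C)C)C(C)C)=CC[C@@H]12 | intermediate
10 | 11,12,13-trinor-10αH-eremophil-7-ene-3,9-dione | O=C1C=CC[C@]2(C)[C@@H](C)C(=O)CC[C@@H]12 | intermediate
11 | 9-(tert-butyldimethylsilyloxy)-7βH,10αH-eremophila-8,11-dien-3-one | C=C(C)[C@@H]1C[C@]2(C)[C@@H](C)C(=O)CC[C@H]2C(O[Si](C)(C)C(C)(C)C)=C1 | intermediate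
12 | 9-(tert-butyldimethylsilyloxy)-7βH,10αH-eremophila-8,11-dien-3α-ol | C=C(C)[C@@H]1C[C@]2(C)[C@@H](C)[C@H](O)CC[C@H]2C(O[Si](C)(C)C(C)(C)C)=C1 | intermediate
13 | angelic acid | C/C=C(/C)C(=O)O | starting material
14 | angelic 2,4,6-trichlorobenzoic anhydride | C/C=C(/C)C(=O)OC(=O)c1c(Cl)cc(Cl)cc1Cl | intermediate
15 | 3α-angeloyloxy-9-(tert-butyldimethylsilyloxy)-7βH,10αH-eremophila-8,11-diene | C=C(C)[C@@H]1C[C@]2(C)[C@@H](C)[C@H](OC(=O)/C(C)=C\C)CC[C@H]2C(O[Si](C)(C)C(C)(C)C)=C1 | intermediate
16 | 3α-angeloyloxy-9β-(tert-butyldimethylsilyloxy)-8α,9α-epoxy-7βH,10αH-eremophil-11-ene | C=C(C)[C@@H]1C[C@]2(C)[C@@H](C)[C@H](OC(=O)/C(C)=C\C)CC[C@H]2[C@]3(O[Si](C)(C)C(C)(C)C)O[C@H]13 | intermediate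
17 | 3α-angeloyloxy-8α-(tert-butyldimethylsilyloxy)-7βH,10αH-eremophil-11-en-9-one | C=C(C)[C@@H]1C[C@]2(C)[C@@H](C)[C@H](OC(=O)/C(C)=C\C)CC[C@H]2C(=O)[C@@H]1O[Si](C)(C)C(C)(C)C | intermediate
18 | 3α-angeloyloxy-8α-(tert-butyldimethylsilyloxy)-7βH,10αH-eremophil-11-en-9α-ol | C=C(C)[C@@H]1C[C@]2(C)[C@@H](C)[C@H](OC(=O)/C(C)=C\C)CC[C@H]2[C@H](O)[C@@H]1O[Si](C)(C)C(C)(C)C | intermediate
19 | ethyl but-2-ynoate | CC#CC(=O)OCC | starting material
20 | ethyl (E)-3-methylpent-2-enoate | CC/C(C)=C/C(=O)OCC | intermediate
21 | (E)-3-methylpent-2-enoic acid | CC/C(C)=C/C(=O)O | intermediate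
22 | (E)-3-methylpent-2-enoic 2,4,6-trichlorobenzoic anhydride | CC/C(C)=C/C(=O)OC(=O)c1c(Cl)cc(Cl)cc1Cl | intermediate
23 | 3α-angeloyloxy-8α-(tert-butyldimethylsilyloxy)-9α-[(E)-3-methylpent-2-enoyloxy]-7βH,10αH-eremophil-11-ene | C=C(C)[C@@H]1C[C@]2(C)[C@@H](C)[C@H](OC(=O)/C(C)=C\C)CC[C@H]2[C@H](OC(=O)/C=C(\C)CC)[C@@H]1O[Si](C)(C)C(C)(C)C | intermediate
24 | 3α-angeloyloxy-9α-[(E)-3-methylpent-2-enoyloxy]-7βH,10αH-eremophil-11-en-8α-ol | C=C(C)[C@@H]1C[C@]2(C)[C@@H](C)[C@H](OC(=O)/C(C)=C\C)CC[C@H]2[C@H](OC(=O)/C=C(\C)CC)[C@@H]1O | intermediate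
25 | (3R,4R,5R,7S,9S,10R)-3α-angeloyloxy-9α-[(E)-3-methylpent-2-enoyloxy]-7βH,10αH-eremophil-11-en-8-one | C=C(C)[C@@H]1C[C@]2(C)[C@@H](C)[C@H](OC(=O)/C(C)=C\C)CC[C@H]2[C@H](OC(=O)/C=C(\C)CC)C1=O | target

**Step count and risks**

Total steps: 16. Longest linear sequence: 14 (steps 1–11 and 14–16; steps 12–13 make the acid 21).

Steps most likely to fail:

Step 3 (labelled). What may go wrong: the chiral Lewis acid may not activate the β-methyl enone enough, may desilylate the diene, or may give poor face selectivity. Fallback: 4 and 5 are joined with the achiral AlBr3 Lewis acid carrying a little AlMe3, a known promoter for Diels–Alder reactions of 3-methylcyclohex-2-enone with 2-silyloxydienes. This should give racemic 6, that is 6 together with its mirror image ent-6 F1. Steps 4 and 5 then give racemic 8, that is 8 with ent-8 F3, formed via ent-7 F2. The racemate is resolved by the sulfoximine method for ketones: lithiated (S)-N,S-dimethyl-S-phenylsulfoximine (n-BuLi, THF, −78 °C) adds to the C9 ketone from the open α face and gives the diastereomeric β-hydroxysulfoximine F4 (from 8) and β-hydroxysulfoximine F5 (from ent-8). These are separated on silica, and F4 is heated in toluene to release 8 as a single enantiomer. The route continues at step 6.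

Step 11. What may go wrong: hydride delivery from the α face, or base-induced C8 epimerisation and 1,2-silyl migration before reduction. Fallback: the 9β-alcohol F6 formed from 17 in that case is kept. It is mesylated (MsCl, Et3N) to mesylate F7, the silyl group is removed with HF·pyridine to give hydroxy mesylate F8, and Dess–Martin oxidation gives α-mesyloxy ketone F9, whose leaving group is axial and aligned with the C8 carbonyl. SN2 displacement with the cesium salt of 21 (Cs2CO3, DMF, rt) inverts C9 and should give the target 25 directly.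

Step 8. What may go wrong: partial cleavage of the silyl enol ether by amide in liquid ammonia, or incomplete stereocontrol of the electron-transfer reduction. Fallback: 11 is reduced with LiBH(s-Bu)3 (THF, −78 °C), which attacks from the open α (equatorial) side and should give the axial 3β-alcohol F10. Mitsunobu esterification with angelic acid 13 (PPh3, diisopropyl azodicarboxylate, toluene) inverts C3 and gives angelate 15 directly. The route resumes at step 10.

Further compounds

F1 | step 3 | ent-6, mirror image of the endo adduct | C1C[C@@]2(C)[C@H](CS3)C(O[Si](C(C)C)(C(C)C)C(C)C)=C[C@H]3[C@H]2C(=O)C1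
F2 | step 3 | ent-7, mirror image of the cis-fused ketone | C1C[C@@]2(C)[C@H](C)C(O[Si](C(C)C)(C(C)C)C(C)C)=CC[C@H]2C(=O)C1
F3 | step 3 | ent-8, mirror image of the trans-fused ketone | C1C[C@@]2(C)[C@H](C)C(O[Si](C(C)C)(C(C)C)C(C)C)=CC[C@@H]2C(=O)C1
F4 | step 3 | 9β-hydroxy-9α-{[(S)-N-methyl-S-phenylsulfonimidoyl]methyl} adduct of 8 | C1C[C@]2(C)[C@@H](C)C(O[Si](C(C)C)(C(C)C)C(C)C)=CC[C@H]2[C@](O)(C[S@](=NC)(=O)c3ccccc3)C1
F5 | step 3 | corresponding (S)-sulfoximine adduct of ent-8 | C1C[C@@]2(C)[C@H](C)C(O[Si](C(C)C)(C(C)C)C(C)C)=CC[C@@H]2[C@@](O)(C[S@](=NC)(=O)c3ccccc3)C1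
F6 | step 11 | 3α-angeloyloxy-8α-(tert-butyldimethylsilyloxy)-7βH,10αH-eremophil-11-en-9β-ol | C=C(C)[C@@H]1C[C@]2(C)[C@@H](C)[C@H](OC(=O)/C(C)=C\C)CC[C@H]2[C@@H](O)[C@@H]1O[Si](C)(C)C(C)(C)C
F7 | step 11 | 9β-methanesulfonate of F6 | C=C(C)[C@@H]1C[C@]2(C)[C@@H](C)[C@H](OC(=O)/C(C)=C\C)CC[C@H]2[C@@H](OS(C)(=O)=O)[C@@H]1O[Si](C)(C)C(C)(C)C
F8 | step 11 | 3α-angeloyloxy-9β-(methanesulfonyloxy)-7βH,10αH-eremophil-11-en-8α-ol | C=C(C)[C@@H]1C[C@]2(C)[C@@H](C)[C@H](OC(=O)/C(C)=C\C)CC[C@H]2[C@@H](OS(C)(=O)=O)[C@@H]1O
F9 | step 11 | 3α-angeloyloxy-9β-(methanesulfonyloxy)-7βH,10αH-eremophil-11-en-8-one | C=C(C)[C@@H]1C[C@]2(C)[C@@H](C)[C@H](OC(=O)/C(C)=C\C)CC[C@H]2[C@@H](OS(C)(=O)=O)C1=O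
F10 | step 8 | 9-(tert-butyldimethylsilyloxy)-7βH,10αH-eremophila-8,11-dien-3β-ol | C=C(C)[C@@H]1C[C@]2(C)[C@@H](C)[C@@H](O)CC[C@H]2C(O[Si](C)(C)C(C)(C)C)=C1
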